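In a one-step world, ring made and starting material lost are the same amount. The grey flask, at 50 °C, shows otherwise, so I set those two amounts against each other. Dividing one rate by the other removes time.

| flask | starting material | protic impurity | temperature | remark | time |
|---|---|---|---|---|---|
| grey | 2.8 M | 0.056 M | 50 °C | the very flask that is asked about, followed so far |  |
| teal | 2.8 M | 0.056 M | 56 °C | run made earlier |  |
| flask | 2.8 M | 0.0560 M | 50 °C |  | 40 h |

| run | time / h | ring / % | starting material / % |
|---|---|---|---|
| grey | 5.00 | 39.4 | 43.8 |
| grey | 10.0 | 54.1 | 21.4 |
| grey | 15.0 | 63.4 | 8.9 |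
| grey | 20.0 | 63.7 | 3.0 |
| grey | 25.0 | 65.4 | 1.5 |
| grey | 30.0 | 66.3 | 2.2 |
| teal | 5.00 | 59.6 | 19.8 |
| teal | 10.0 | 70.0 | 3.2 |
| teal | 15.0 | 72.5 | 0.9 |
| teal | 20.0 | 72.5 | 0 |
| teal | 25.0 | 73.5 | 1.3 |
| teal | 30.0 | 71.7 | 1.0 |

(standard deviation of a reading: 1 percentage point)

- ring that was removed still counts

- autumn: change nothing and wait 20 h more
- dawn: at 40 h take out 90 % of the ring then present, then wait 20 h
- midnight: at 40 h raise the temperature by 15 K, then wait 20 h

* ring, in percent of the starting material first charged, at 40 h
* the option that brings most further ring ("none" if no option brings more than 2 percentage points) (autumn / dawn / midnight / none)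
* ring present, with what was taken out counted in, in percent of the starting material first charged, after dawn
* ring present, with what was taken out counted in, in percent of the starting material first charged, after midnight

Grey readings from 20.0 h on give 0.666 for ring made per starting material consumed, the selectivity.

S = [ring] / ([starting material charged] − [starting material])

Grey starting material falls from 43.8 % at 5.00 h to 8.9 % at 15.0 h, a first-order reading of 0.159 h⁻¹. Carried to 40 h, that leaves 0.166 %.

ring at 40 h = S × consumed = 66.5 %

further ring = S × left = 0.11 percentage points

That gain is less than the mark of 2 points, so I choose none. I assume ring gives nothing back: teal ring reads 72.5 % at 15.0 h and 71.7 % at 30.0 h, a difference inside the scatter. Taking ring out or heating then acts on the same remnant, and I reckon 66.6 % after dawn and after midnight.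

The forecast gives 66.5 % (65 % to 68 %), none as best, 66.6 % after dawn and 66.7 % after midnight, holding that “The plateau is therefore set by exhausted feed, not by equilibrium”.

The flask gives 66.6 %, best none, 66.7 % after dawn and 66.6 % after midnight.

    starting material → ring (k = 0.130 h⁻¹, Ea = 114 kJ mol⁻¹)
    2 starting material → open dimer (k = 0.00260 L mol⁻¹ h⁻¹, Ea = 104 kJ mol⁻¹)
    starting material + ring → side product (k = 0.0220 L mol⁻¹ h⁻¹, Ea = 68.0 kJ mol⁻¹)
    starting material + protic impurity → quenched substrate (k = 2.20 L mol⁻¹ h⁻¹, Ea = 60.0 kJ mol⁻¹)
    (constants at 50 °C)

Every step of this scheme takes starting material, and the flask holds 0.120 % of it at 40.0 h. The neighbour flask has the same charge and temperature but stops at 15 h, with 8.5 % of its starting material left. With S from grey, I reckon 60.9 % ring there, and that flask holds 62.1 %. S times its remnant is 5.7 points, more than the mark of 2 points. Left until 40 h, the flask stands 4.5 points above the neighbour, at 66.6 %.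

The runs were generated by integration with constants of no real substance; the scatter is artificial.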